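## The problem

Ophioglonol prenyl ether (16) is a 5,7,3',4'-tetrahydroxyflavone with a CH2–O–prenyl group on C3. The skeleton is a chromone (rings A and C) joined through the C2–C1' bond to a catechol (ring B), plus one extra carbon on C3 that carries an allylic ether. The molecule has no stereocentre, so nothing has to be controlled or relayed; the difficulties are regiochemistry, chemoselectivity and protecting groups. The prenyl ether is the most fragile part: it does not survive hydrogenolysis, strong protic or Lewis acids, or boron-halide dealkylation. Benzyl and methyl protection of the phenols is therefore excluded, and groups that leave with fluoride are required. The catechol is oxidised to an ortho-quinone in basic aerated media, the pyranone ring opens when hard nucleophiles attack C2, and the C5 hydroxyl is chelated to C4=O and is hard to protect once ring C exists. The feature that opens a short route is the substitution pattern of ring B. C2'–C3'–C4'–C5' is a four-carbon chain with oxygen on its two inner atoms, which is a 2,3-dioxygenated buta-1,3-diene. C1'–C6' is a two-carbon unit that can be an alkyne on C2, where it is conjugated through C2=C3 with the C4 carbonyl and so is an acceptor alkyne.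

## Retrosynthesis

**16 from 15 and 14.** The four O–H bonds of 16 are traced back to O–Si bonds in the tetrasilyl flavone 15 (two TMS groups on ring B, two TIPS groups on ring A). All four leave with buffered fluoride, the one reagent class to which the prenyl ether, the catechol and the pyranone are all indifferent. Compound 15 is in turn the dehydrogenation product of the cyclohexa-1,4-diene 14, which carries two hydrogens more than the arene (at C2' and C5'). Both CH2 groups of 14 are doubly allylic and the ring is an enediol bis-silyl ether, so the forward step only needs a mild hydride acceptor.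

**14 from 11 and 13.** The C1'–C2' and C5'–C6' bonds are cut together, which is a retro-Diels–Alder reaction of the cyclohexa-1,4-diene. This gives the 2-ethynylchromone 11 and the symmetric diene 13. The neighbouring cut, the C2–C1' biaryl bond, would need a preformed, doubly protected catechol metal reagent. The chosen cut instead delivers both ring B oxygens from a C4 building block, at the correct positions by symmetry. The forward reaction needs periselectivity only: the diene must add to the terminal alkyne and to nothing else.

**13 from 12.** The two O–Si bonds of the diene are cut to give butane-2,3-dione (12). A single double enol silylation makes 13; it can also be bought, but a freshly distilled batch is preferable for a slow cycloaddition.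

**11 from 10, 8 and 9, and 8 from 6.** The C2–C(sp) bond is cut to give the 2-iodochromone 8 and ethynyltrimethylsilane (9), with the C-silyl alkyne 10 as the coupled intermediate. The iodide is traced to the C2–H chromone 6 through the chlorozinc species 7. This uses the one acidic vinylic hydrogen of 6 and avoids building ring C around a preinstalled alkyne, where an ynone would compete as an acceptor for the phenol. The forward steps need a base mild enough for aryl silyl ethers, and a C-desilylation that leaves the O-silyl groups in place.

**6 from 4 and 5.** The O–CH2 bond on the prenyl side is cut to give the primary alcohol 4 and prenyl bromide (5). Cutting on the chromone side instead would need a 3-(halomethyl)chromone, which is prone to attack at C2. The forward alkylation must avoid a free alkoxide, because the pyranone and the aryl silyl ethers are both base-sensitive.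

**4 from 3, 2 and 1.** The alcohol 4 is the reduction product of the 3-formylchromone 3. In 3 the bonds O1–C2, C2–C3 and C3–CHO are cut at once, which leads to the acetophenone 2 and two formyl equivalents (Vilsmeier–Haack). The side-chain carbon is thus in place from the moment ring C closes. Compound 2 is 2,4,6-trihydroxyacetophenone (1) with two of its three hydroxyls silylated. Silylating before ring closure solves the problem of the future C5 oxygen, because at the acetophenone stage the two ortho hydroxyls are equivalent and the second one remains chelated.

## Roads not taken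

**Alternative 1: carbene-catalysed acyl anion closure of C3–C4.** The cut is the C3–C4 bond of ring C. In the forward direction the aldehyde A1, an ortho-(1-arylpropargyloxy)benzaldehyde carrying all four oxygens as TIPS ethers, would be treated with a thiazolium-derived N-heterocyclic carbene and K2CO3. The acyl anion equivalent would add to the proximal alkyne carbon in a 6-exo-dig closure and give the 3-methyleneflavanone A2. The merits are real: the closure is metal-free and mild, this type of hydroacylation is established on simpler O-propargyl salicylaldehydes, ring B arrives ready-made, and the exocyclic enone is set up for conjugate addition of the allylic alcohol that supplies the prenyl group. The weak points for this target lie in the oxidation level. A2 is a flavanone with a C2 stereocentre that the target does not have, so stereochemical information is created and then destroyed. After the ether is attached, the C2–C3 bond must be dehydrogenated in the presence of the prenyl ether. Under the basic conditions the exocyclic alkene can also migrate into the ring, which removes the handle for the ether oxygen. Assembly of A1 further requires O-alkylation of a hindered, chelated phenol with a secondary propargylic electrophile. On precedent for the ring-forming step this road is ahead of the chosen plan, whose dienophile is untested. Against that, the chosen plan keeps C2 and C3 at the flavone oxidation level throughout and makes the side-chain ether by a plain alkylation before the key step.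

**Alternative 2: Friedel–Crafts closure of the pyranone at C4–C4a.** The cut is the C4–C4a bond. In the forward direction the (Z)-3-aryloxyacrylic acid A3 would be activated in P2O5/MeSO3H and the acylium carbon would attack the 3,5-dimethoxyphenoxy ring to give the tetramethoxyflavone A4. This is the most reliable ring closure of the four: it is classical and scalable, the symmetric phenoxy ring poses no regiochemical question, and the flavone oxidation level is reached directly. The price is paid in protecting groups. The strongly acidic medium forces methyl ethers. Removing four aryl methyl ethers needs boron or aluminium halides, which a prenyl ether does not survive. The C3 methoxymethyl group would therefore have to be exchanged for the prenyloxymethyl group only after global demethylation, on a substrate with four free phenols. The tetrasubstituted acid A3 is also not trivial to assemble with the required geometry. The chosen plan is weaker in its ring-forming step. What it sets against this is an end game in which every protecting group is a fluoride-labile silyl ether and the prenyl ether is installed early on a simple primary alcohol.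

**Alternative 3: one-carbon ring expansion of a benzofuranone enol ether.** The cut inserts C3 between C2 and C4, forming C2–C3 and C3–C4. In the forward direction dibromocarbene (from CHBr3 and KOtBu) would add to the enol ether double bond of A5, the enol silyl ether of a 2-aryl-benzofuran-3(2H)-one. The cyclopropane would open with loss of bromide and of the enol silyl group to give the 3-bromoflavone A6. Ring B again needs no construction, and A6 is a more versatile branching point than any intermediate of the chosen route, because the C3 bromide can be cross-coupled with many partners. The weak points are three. The carbene is generated with a strong alkoxide base in the presence of five base-labile aryl or enol silyl ethers. Carbene ring expansion of such electron-rich, fully substituted benzofuran enol ethers is much less secure than for indoles or simple enol ethers. The side chain must then be attached by an sp2–sp3 coupling of a hindered bromide with an alkoxymethyl metal reagent. The chosen plan avoids strong-base chemistry after silylation and brings the side-chain carbon in at the start by formylation. It accepts in return a longer linear sequence to the dienophile.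

Key step: step 9

Remark: the LiCl of the zinc amide base is treated as a spectator, so intermediate 7 is drawn as the plain chlorozinc species. Diene 13 is prepared in one step, although it can also be purchased.

## Route

Step 1
Reactants: 1 2,4,6-trihydroxyacetophenone
Product: 2 1-[2-hydroxy-4,6-bis(triisopropylsilyloxy)phenyl]ethanone
Conditions: TIPSCl (2.1 equiv), imidazole, DMF, 0 °C to rt
Reagents that add atoms: chlorotriisopropylsilane, CC(C)[Si](Cl)(C(C)C)C(C)C
Why: Phenol silylation (silyl ether formation); the para hydroxyl and one ortho hydroxyl react, while the remaining ortho hydroxyl is chelated to the acetyl carbonyl and should stay free. Placing the future O5 group now avoids silylating a chelated 5-hydroxychromone later.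

Step 2
Reactants: 2 1-[2-hydroxy-4,6-bis(triisopropylsilyloxy)phenyl]ethanone
Product: 3 4-oxo-5,7-bis(triisopropylsilyloxy)-4H-chromene-3-carbaldehyde
Conditions: POCl3 (3 equiv), DMF, 0 °C to rt; then ice/H2O
Reagents that add atoms: N,N-dimethylformamide, CN(C)C=O; water, O
Why: Vilsmeier–Haack double formylation of the acetyl methyl group with ring closure by the free phenol, the standard route from 2-hydroxyacetophenones to 3-formylchromones; DMF supplies C2 and the formyl carbon, and water supplies the formyl oxygen on hydrolysis. Aryl TIPS ethers tolerate the acidic medium, and their bulk shields the two ring CH positions from electrophilic formylation.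

Step 3
Reactants: 3 4-oxo-5,7-bis(triisopropylsilyloxy)-4H-chromene-3-carbaldehyde
Product: 4 3-(hydroxymethyl)-5,7-bis(triisopropylsilyloxy)-4H-chromen-4-one
Conditions: 9-BBN (1.1 equiv), THF, 0 °C to rt; then MeOH
Reagents that add atoms: none
Why: Chemoselective 1,2-reduction of a conjugated aldehyde by a dialkylborane; the vinylogous ester carbonyl C4=O and the C2=C3 bond are far less reactive. This avoids the hydride attack at C2 that opens chromones with NaBH4.

Step 4
Reactants: 4 3-(hydroxymethyl)-5,7-bis(triisopropylsilyloxy)-4H-chromen-4-one, 5 prenyl bromide (1-bromo-3-methylbut-2-ene)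
Product: 6 3-[(3-methylbut-2-enyloxy)methyl]-5,7-bis(triisopropylsilyloxy)-4H-chromen-4-one
Conditions: Ag2O (2 equiv), 4 Å MS, CH2Cl2, rt, dark
Reagents that add atoms: none
Why: Williamson-type etherification with neutral Ag2O activation of the allylic bromide; no free alkoxide is formed, so the pyranone ring and the aryl silyl ethers are not attacked. Substitution at the primary terminus of the prenyl unit is favoured.

Step 5
Reactants: 6 3-[(3-methylbut-2-enyloxy)methyl]-5,7-bis(triisopropylsilyloxy)-4H-chromen-4-one
Product: 8 2-iodo-3-[(3-methylbut-2-enyloxy)methyl]-5,7-bis(triisopropylsilyloxy)-4H-chromen-4-one, via C2-chlorozinc chromone 7 (not isolated)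
Conditions: TMPZnCl·LiCl (1.3 equiv), THF, 25 °C; then I2, 0 °C
Reagents that add atoms: iodine, II
Why: Deprotonative zincation of the chromone C2–H by a TMP zinc amide, followed by iodinolysis of the C–Zn bond. C2–H is the only vinylic hydrogen, it is acidified by O1 and the enone, and the side-chain ether oxygen is a neighbouring donor. The mild base tolerates the carbonyl and the silyl ethers.

Step 6
Reactants: 8 2-iodo-3-[(3-methylbut-2-enyloxy)methyl]-5,7-bis(triisopropylsilyloxy)-4H-chromen-4-one, 9 ethynyltrimethylsilane
Product: 10 3-[(3-methylbut-2-enyloxy)methyl]-5,7-bis(triisopropylsilyloxy)-2-[(trimethylsilyl)ethynyl]-4H-chromen-4-one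
Conditions: Pd(PPh3)2Cl2 (3 mol%), CuI (5 mol%), Et3N, THF, rt
Reagents that add atoms: none
Why: Sonogashira coupling; the 2-iodochromone is a vinylogous acyl iodide that adds readily to zerovalent palladium. A tertiary amine base cannot displace the iodide by addition–elimination.

Step 7
Reactants: 10 3-[(3-methylbut-2-enyloxy)methyl]-5,7-bis(triisopropylsilyloxy)-2-[(trimethylsilyl)ethynyl]-4H-chromen-4-one
Product: 11 2-ethynyl-3-[(3-methylbut-2-enyloxy)methyl]-5,7-bis(triisopropylsilyloxy)-4H-chromen-4-one
Conditions: AgNO3 (10 mol%), acetone/H2O, rt
Reagents that add atoms: none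
Why: AgNO3-catalysed protiodesilylation of a trimethylsilyl alkyne, which is selective for the C(sp)–Si bond over O–Si bonds. It runs at neutral pH, so the aryl TIPS ethers stay and no alkoxide is present to add to the activated alkyne.

Step 8
Reactants: 12 butane-2,3-dione
Product: 13 2,3-bis(trimethylsilyloxy)buta-1,3-diene
Conditions: TMSOTf (2.2 equiv), Et3N, Et2O, 0 °C to rt; distillation
Reagents that add atoms: trimethylsilyl trifluoromethanesulfonate, C[Si](C)(C)OS(=O)(=O)C(F)(F)F
Why: Double enol silylation of a 1,2-diketone with a silyl triflate and a tertiary amine (silyl enol ether formation), the standard preparation of this diene.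

Step 9
Reactants: 11 2-ethynyl-3-[(3-methylbut-2-enyloxy)methyl]-5,7-bis(triisopropylsilyloxy)-4H-chromen-4-one, 13 2,3-bis(trimethylsilyloxy)buta-1,3-diene
Product: 14 2-[4,5-bis(trimethylsilyloxy)cyclohexa-1,4-dien-1-yl]-3-[(3-methylbut-2-enyloxy)methyl]-5,7-bis(triisopropylsilyloxy)-4H-chromen-4-one
Conditions: 13 (5 equiv), BHT (cat.), toluene, 140 °C, sealed tube; crude product taken on directly
Reagents that add atoms: none
Why: A thermal Diels–Alder reaction of normal electron demand: the HOMO of the electron-rich diene 13 overlaps with the LUMO of the alkyne, which is lowered by conjugation through C2=C3 with the C4 carbonyl (a vinylogous ynone), and C1'–C2' and C5'–C6' form suprafacially in one step. The closest known reaction type is the cycloaddition of 2,3-bis(silyloxy)butadienes with acetylenic esters and ketones to give 4,5-bis(silyloxy)cyclohexa-1,4-dienes; the chromonyl alkyne is a new member of that dienophile class. The six-membered carbocycle that becomes ring B is closed by an intermolecular [4+2] annulation, four carbons from the diene and two from the alkyne, with both new bonds made in the same step. No stereocentre is formed. Regiochemistry is not an issue because the diene is symmetric, so either orientation gives the same adduct. The selectivity that matters is periselectivity: the terminal, unhindered alkyne is the only acceptor π bond that is both conjugated and accessible, whereas C2=C3 is tetrasubstituted, the prenyl alkene is electron-rich and the C4 carbonyl is a vinylogous ester. The reaction is supported by excess diene, a radical inhibitor against alkyne oligomerisation, and TIPS ethers that withstand prolonged heating.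

Step 10
Reactants: 14 2-[4,5-bis(trimethylsilyloxy)cyclohexa-1,4-dien-1-yl]-3-[(3-methylbut-2-enyloxy)methyl]-5,7-bis(triisopropylsilyloxy)-4H-chromen-4-one
Product: 15 2-[3,4-bis(trimethylsilyloxy)phenyl]-3-[(3-methylbut-2-enyloxy)methyl]-5,7-bis(triisopropylsilyloxy)-4H-chromen-4-one
Conditions: DDQ (1.0 equiv), dry toluene, 0 °C
Reagents that add atoms: none
Why: Dehydrogenative aromatisation of a cyclohexa-1,4-diene by a quinone (hydride abstraction from a doubly allylic CH2, then proton loss). Both CH2 groups are doubly allylic and the cation is stabilised by the silyloxy groups, so one equivalent of DDQ should be consumed in the cold before it can attack the prenyl ether, whose oxidative cleavage needs water and longer times.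

Step 11
Reactants: 15 2-[3,4-bis(trimethylsilyloxy)phenyl]-3-[(3-methylbut-2-enyloxy)methyl]-5,7-bis(triisopropylsilyloxy)-4H-chromen-4-one
Product: 16 ophioglonol prenyl ether, 2-(3,4-dihydroxyphenyl)-5,7-dihydroxy-3-[(3-methylbut-2-enyloxy)methyl]-4H-chromen-4-one
Conditions: TBAF, AcOH, THF, 0 °C, argon
Reagents that add atoms: none
Why: Fluoride-mediated cleavage of aryl silyl ethers, driven by the strength of the Si–F bond. Acetic acid buffers the phenoxides so that the catechol is not oxidised and the pyranone is not opened; the prenyl ether is inert to fluoride.

## Compound list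

1 | 2,4,6-trihydroxyacetophenone | CC(=O)c1c(O)cc(O)cc1O | starting material
2 | 1-[2-hydroxy-4,6-bis(triisopropylsilyloxy)phenyl]ethanone | CC(=O)c1c(O)cc(O[Si](C(C)C)(C(C)C)C(C)C)cc1O[Si](C(C)C)(C(C)C)C(C)C | intermediate
3 | 4-oxo-5,7-bis(triisopropylsilyloxy)-4H-chromene-3-carbaldehyde | O=Cc1coc2cc(O[Si](C(C)C)(C(C)C)C(C)C)cc(O[Si](C(C)C)(C(C)C)C(C)C)c2c1=O | intermediate
4 | 3-(hydroxymethyl)-5,7-bis(triisopropylsilyloxy)-4H-chromen-4-one | OCc1coc2cc(O[Si](C(C)C)(C(C)C)C(C)C)cc(O[Si](C(C)C)(C(C)C)C(C)C)c2c1=O | intermediate
5 | prenyl bromide (1-bromo-3-methylbut-2-ene) | CC(C)=CCBr | starting material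
6 | 3-[(3-methylbut-2-enyloxy)methyl]-5,7-bis(triisopropylsilyloxy)-4H-chromen-4-one | CC(C)=CCOCc1coc2cc(O[Si](C(C)C)(C(C)C)C(C)C)cc(O[Si](C(C)C)(C(C)C)C(C)C)c2c1=O | intermediate
7 | chloro{3-[(3-methylbut-2-enyloxy)methyl]-4-oxo-5,7-bis(triisopropylsilyloxy)-4H-chromen-2-yl}zinc (LiCl complex, not isolated) | CC(C)=CCOCc1c([Zn]Cl)oc2cc(O[Si](C(C)C)(C(C)C)C(C)C)cc(O[Si](C(C)C)(C(C)C)C(C)C)c2c1=O | intermediate
8 | 2-iodo-3-[(3-methylbut-2-enyloxy)methyl]-5,7-bis(triisopropylsilyloxy)-4H-chromen-4-one | CC(C)=CCOCc1c(I)oc2cc(O[Si](C(C)C)(C(C)C)C(C)C)cc(O[Si](C(C)C)(C(C)C)C(C)C)c2c1=O | intermediate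
9 | ethynyltrimethylsilane | C#C[Si](C)(C)C | starting material
10 | 3-[(3-methylbut-2-enyloxy)methyl]-5,7-bis(triisopropylsilyloxy)-2-[(trimethylsilyl)ethynyl]-4H-chromen-4-one | CC(C)=CCOCc1c(C#C[Si](C)(C)C)oc2cc(O[Si](C(C)C)(C(C)C)C(C)C)cc(O[Si](C(C)C)(C(C)C)C(C)C)c2c1=O | intermediate
11 | 2-ethynyl-3-[(3-methylbut-2-enyloxy)methyl]-5,7-bis(triisopropylsilyloxy)-4H-chromen-4-one | CC(C)=CCOCc1c(C#C)oc2cc(O[Si](C(C)C)(C(C)C)C(C)C)cc(O[Si](C(C)C)(C(C)C)C(C)C)c2c1=O | intermediate
12 | butane-2,3-dione | CC(=O)C(C)=O | starting material
13 | 2,3-bis(trimethylsilyloxy)buta-1,3-diene | C=C(O[Si](C)(C)C)C(=C)O[Si](C)(C)C | intermediate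
14 | 2-[4,5-bis(trimethylsilyloxy)cyclohexa-1,4-dien-1-yl]-3-[(3-methylbut-2-enyloxy)methyl]-5,7-bis(triisopropylsilyloxy)-4H-chromen-4-one | CC(C)=CCOCc1c(C2=CCC(O[Si](C)(C)C)=C(O[Si](C)(C)C)C2)oc2cc(O[Si](C(C)C)(C(C)C)C(C)C)cc(O[Si](C(C)C)(C(C)C)C(C)C)c2c1=O | intermediate
15 | 2-[3,4-bis(trimethylsilyloxy)phenyl]-3-[(3-methylbut-2-enyloxy)methyl]-5,7-bis(triisopropylsilyloxy)-4H-chromen-4-one | CC(C)=CCOCc1c(-c2ccc(O[Si](C)(C)C)c(O[Si](C)(C)C)c2)oc2cc(O[Si](C(C)C)(C(C)C)C(C)C)cc(O[Si](C(C)C)(C(C)C)C(C)C)c2c1=O | intermediate
16 | ophioglonol prenyl ether, 2-(3,4-dihydroxyphenyl)-5,7-dihydroxy-3-[(3-methylbut-2-enyloxy)methyl]-4H-chromen-4-one | CC(C)=CCOCc1c(-c2ccc(O)c(O)c2)oc2cc(O)cc(O)c2c1=O | target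

## Step count and risks

Total: 11 steps. Longest linear sequence: 10 steps (steps 1 to 7 and 9 to 11); step 8 is a one-step side branch.

**Step 9 (key step).** The most likely failure is insufficient activation of the dienophile. The alkyne is activated only vinylogously, and the two silyloxy groups on ring A donate into the carbonyl, so the cycloaddition may be slower than thermal oligomerisation of the alkyne or loss of the diene by hydrolysis and self-reaction. The fallback gives up the construction of ring B and attaches it whole by a Negishi coupling. It sets out from 6, which is zincated to 7 as in step 5. Coupling of 7 (Pd(OAc)2 with SPhos, THF, 50 °C) with 4-bromo-1,2-bis(tert-butyldimethylsilyloxy)benzene F1, made from 4-bromocatechol with TBSCl and imidazole, would give 2-[3,4-bis(tert-butyldimethylsilyloxy)phenyl]-3-[(3-methylbut-2-enyloxy)methyl]-5,7-bis(triisopropylsilyloxy)-4H-chromen-4-one F2. Buffered fluoride as in step 11 then returns to the route at 16.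

**Step 2.** Electrophilic formylation of the electron-rich aromatic ring may compete with formylation of the acetyl group, and silyl ethers may be lost in the acidic medium. The fallback builds ring C under neutral conditions and also bypasses the selective reduction of step 3. It sets out from 2, which is condensed with N,N-dimethylformamide dimethyl acetal (toluene, 80 °C) to the enaminone (E)-3-(dimethylamino)-1-[2-hydroxy-4,6-bis(triisopropylsilyloxy)phenyl]prop-2-en-1-one F3. Iodine-induced cyclisation (I2, CHCl3, rt) gives 3-iodo-5,7-bis(triisopropylsilyloxy)-4H-chromen-4-one F4. Stille hydroxymethylation with (tributylstannyl)methanol (Pd(PPh3)4, dioxane, 90 °C) comes back to the route at 4.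

**Step 4.** The etherification may be sluggish, which gives time for silyl migration onto the primary alcohol or for substitution through the tertiary terminus of the prenyl cation. The fallback reverses the polarity of the ether synthesis. It sets out from 4, which is converted by an Appel reaction (CBr4, PPh3, CH2Cl2, 0 °C) into 3-(bromomethyl)-5,7-bis(triisopropylsilyloxy)-4H-chromen-4-one F5. Ag2O-assisted substitution with 3-methylbut-2-en-1-ol (CH2Cl2, rt) returns to the route at 6. The derived cation is stabilised by O1, and the conjugated chromone is the thermodynamic product.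

**Step 10.** The oxidant may over-oxidise by cleaving the prenyl ether, or the silyl enol ethers may hydrolyse before the dehydrogenation occurs. The fallback removes silicon first and oxidises afterwards. It sets out from 14, which with TBAF/AcOH (THF, 0 °C) would give the racemic acyloin 5,7-dihydroxy-2-(4-hydroxy-5-oxocyclohex-1-en-1-yl)-3-[(3-methylbut-2-enyloxy)methyl]-4H-chromen-4-one F6, in equilibrium with its regioisomer through the enediol. Aerobic oxidation of the acyloin (air, catalytic Cu(OAc)2, MeOH, then Na2S2O4 work-up to reduce any ortho-quinone) gives the 1,2-dione, which is the keto tautomer of the catechol, and so returns to the route at 16.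

**Step 7.** Aryl silyl ethers may be lost, or water may add to the activated alkyne, during the C-desilylation. The fallback avoids the C-silyl alkyne altogether. It sets out from 8, which in a Stille coupling with tributyl(ethynyl)stannane (Pd(PPh3)4, toluene, 60 °C) would give 11 directly; this route makes no new compound (F0).

## Further compounds

F1 | step 9 | 4-bromo-1,2-bis(tert-butyldimethylsilyloxy)benzene | CC(C)(C)[Si](C)(C)Oc1ccc(Br)cc1O[Si](C)(C)C(C)(C)C
F2 | step 9 | 2-[3,4-bis(tert-butyldimethylsilyloxy)phenyl]-3-[(3-methylbut-2-enyloxy)methyl]-5,7-bis(triisopropylsilyloxy)-4H-chromen-4-one | CC(C)=CCOCc1c(-c2ccc(O[Si](C)(C)C(C)(C)C)c(O[Si](C)(C)C(C)(C)C)c2)oc2cc(O[Si](C(C)C)(C(C)C)C(C)C)cc(O[Si](C(C)C)(C(C)C)C(C)C)c2c1=O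
F3 | step 2 | (E)-3-(dimethylamino)-1-[2-hydroxy-4,6-bis(triisopropylsilyloxy)phenyl]prop-2-en-1-one | CN(C)/C=C/C(=O)c1c(O)cc(O[Si](C(C)C)(C(C)C)C(C)C)cc1O[Si](C(C)C)(C(C)C)C(C)C
F4 | step 2 | 3-iodo-5,7-bis(triisopropylsilyloxy)-4H-chromen-4-one | O=c1c(I)coc2cc(O[Si](C(C)C)(C(C)C)C(C)C)cc(O[Si](C(C)C)(C(C)C)C(C)C)c12
F5 | step 4 | 3-(bromomethyl)-5,7-bis(triisopropylsilyloxy)-4H-chromen-4-one | BrCc1coc2cc(O[Si](C(C)C)(C(C)C)C(C)C)cc(O[Si](C(C)C)(C(C)C)C(C)C)c2c1=O
F6 | step 10 | rac-5,7-dihydroxy-2-(4-hydroxy-5-oxocyclohex-1-en-1-yl)-3-[(3-methylbut-2-enyloxy)methyl]-4H-chromen-4-one | CC(C)=CCOCc1c(C2=CCC(O)C(=O)C2)oc2cc(O)cc(O)c2c1=O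
F0 | step 7 | none | none
A1 | alternative 1 | (S)-2-{1-[3,4-bis(triisopropylsilyloxy)phenyl]prop-2-ynyloxy}-4,6-bis(triisopropylsilyloxy)benzaldehyde | O=Cc1c(O[Si](C(C)C)(C(C)C)C(C)C)cc(O[Si](C(C)C)(C(C)C)C(C)C)cc1O[C@@H](C#C)c1ccc(O[Si](C(C)C)(C(C)C)C(C)C)c(O[Si](C(C)C)(C(C)C)C(C)C)c1
A2 | alternative 1 | (2R)-2-[3,4-bis(triisopropylsilyloxy)phenyl]-3-methylidene-5,7-bis(triisopropylsilyloxy)chroman-4-one | C=C1C(=O)c2c(O[Si](C(C)C)(C(C)C)C(C)C)cc(O[Si](C(C)C)(C(C)C)C(C)C)cc2O[C@@H]1c1ccc(O[Si](C(C)C)(C(C)C)C(C)C)c(O[Si](C(C)C)(C(C)C)C(C)C)c1
A3 | alternative 2 | (Z)-3-(3,5-dimethoxyphenoxy)-3-(3,4-dimethoxyphenyl)-2-(methoxymethyl)prop-2-enoic acid | COC/C(C(=O)O)=C(/Oc1cc(OC)cc(OC)c1)c1ccc(OC)c(OC)c1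
A4 | alternative 2 | 5,7,3',4'-tetramethoxy-3-(methoxymethyl)flavone | COCc1c(-c2ccc(OC)c(OC)c2)oc2cc(OC)cc(OC)c2c1=O
A5 | alternative 3 | 2-[3,4-bis(tert-butyldimethylsilyloxy)phenyl]-3,4,6-tris(tert-butyldimethylsilyloxy)benzofuran | CC(C)(C)[Si](C)(C)Oc1c(-c2ccc(O[Si](C)(C)C(C)(C)C)c(O[Si](C)(C)C(C)(C)C)c2)oc2cc(O[Si](C)(C)C(C)(C)C)cc(O[Si](C)(C)C(C)(C)C)c12
A6 | alternative 3 | 3-bromo-5,7,3',4'-tetrakis(tert-butyldimethylsilyloxy)flavone | Brc1c(-c2ccc(O[Si](C)(C)C(C)(C)C)c(O[Si](C)(C)C(C)(C)C)c2)oc2cc(O[Si](C)(C)C(C)(C)C)cc(O[Si](C)(C)C(C)(C)C)c2c1=O
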